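Read the product readings from the earliest stretch to the latest, and carry along one concentration, the substrate level against which the order of the rate is measured.

| setting | Wednesday's | Tuesday's | Thursday's | Monday's |
|---|---|---|---|---|
| substrate | 0.100 M | 0.0500 M | 0.300 M | 0.100 M |
| partner | 0.300 M | 0.250 M | 0.300 M | 0.300 M |
| catalyst | 0.0100 M | 0.0100 M | 0.0100 M | 0.0100 M |
| time |  |  |  | 55 h |

| Wednesday's run: time / h | Wednesday's run: [product] / M | Tuesday's run: time / h | Tuesday's run: [product] / M | Thursday's run: time / h | Thursday's run: [product] / M |
|---|---|---|---|---|---|
| 0.36 | 0.0016 | 0.36 | 0.0013 | 0.36 | 0.0017 |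
| 0.58 | 0.0026 | 0.58 | 0.0019 | 0.58 | 0.0056 |
| 0.91 | 0.0067 | 0.91 | 0.0058 | 0.91 | 0.0089 |
| 1.4 | 0.0132 | 1.4 | 0.0090 | 1.4 | 0.0167 |
| 2.3 | 0.0225 | 2.3 | 0.0136 | 2.3 | 0.0319 |
| 3.6 | 0.0367 | 3.6 | 0.0219 | 3.6 | 0.0451 |
| 5.7 | 0.0487 | 5.7 | 0.0263 | 5.7 | 0.0627 |
| 9.1 | 0.0573 | 9.1 | 0.0335 | 9.1 | 0.0723 |

(readings scatter by 0.001 M)

- the power of [substrate] that the first rate follows, about the charge of the Wednesday's run; measure it at two percent of substrate made into product (one fixed amount of product, the same in the runs compared)
- the power of [partner] that the first rate follows, about the charge of the Wednesday's run; measure it at two percent of substrate made into product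
- the Tuesday's run starts with 0.0500 M less of substrate and of partner than the Wednesday's run, and with no product. Compared where both hold the same amount of substrate, once fifteen percent of what the Tuesday's run was charged with has turned into product, is the Tuesday's run faster, slower or alike (within a tenth)?
- product in the Monday's run at 55 h, as a share of the substrate charged

- Overall: substrate + partner -> product, with catalyst as catalyst.
- Constant volume, constant temperature.
- Bound and free are read together.
- "The second partner" is partner.
- An order is taken over about fifteen percent of the charge, up and down.

The slow start comes first. Wednesday's run averages 0.00444 M/h up to 0.36 h, slower than the 0.0114 M/h between 0.91 h and 2.3 h. Two percent of its substrate turns between 0.36 h and 0.58 h, inside this start, so the reckoning here is read from the stretch after it.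

In that working stretch, Wednesday's and Thursday's runs share their partner and catalyst charges, so product at 1.4 h compares substrate. Take the rate as following S/(H + S), with S the substrate and W and Th marking the two runs:

q = 0.0167 M / 0.0132 M = 1.27 = (S_Th/S_W)(H + S_W)/(H + S_Th)

H = 0.0459 M

This reading is the turning concentration H, the Michaelis constant, the substrate level at which the rate stands at half its ceiling. The local order is n = H/(H + S), so Wednesday's charge gives

n = 0.314

Tuesday's run, with its lower substrate, has a substrate factor against Wednesday's of

f = 0.761

Its product at 1.4 h stands at 0.682 of Wednesday's, which leaves 0.896 for partner, a poorly held power of 0.601.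

The fade comes last. Thursday's rate falls from 0.0165 M/h to 0.00282 M/h, a factor of 5.85. Yet its substrate still stands at 0.228 M at 9.1 h, and S/(H + S) has moved by a factor of 1.04. Read as a steady decay between the midpoints of the two intervals, Thursday's fade has the constant

k = 0.305 /h

Monday's run has Wednesday's charge, so Wednesday's late rate, decayed to 9.1 h with Thursday's k and summed, gives an estimate of its end:

0.00151 M/h / k + 0.0573 M = 0.0622 M, or 62.2% of the charge

Tuesday's run holds 0.0410 M of substrate at 1.4 h, and Wednesday's holds 0.0427 M at 9.1 h. Near that match Tuesday's reading of 0.00561 M/h is faster than Wednesday's estimate of 0.00151 M/h.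

The forecast gives 0.3 for substrate, 1 for partner, faster and 64%, holding that “substrate is partly saturating”, and it differs from the reckoning here on partner and on the end.

The flask gives a substrate order of 0.18, lower than the reckoned 0.314, a partner order of 1.1, Tuesday's run faster, and 62.3% at 55 h.

    active catalyst + substrate ⇌ catalyst-substrate complex, settled at all times (28.50 /M)
    catalyst-substrate complex + partner → product + active catalyst (10.15 /M/h)
    partner → lost reagent (0.2012 /h)
    catalyst + partner → active catalyst + partner (5.112 /M/h)

At the two-percent point, Thursday's run stands at 0.010 M/h against Wednesday's 0.0089 M/h, a ratio of 1.14, lower than the 1.27 of the readings at 1.4 h. Carried to Tuesday's run, H gives 0.761 for substrate, and partner at its order of 1.1 brings the ratio to Wednesday's to 0.624. The simulated rates of Tuesday's and Wednesday's runs, 0.0061 M/h and 0.0089 M/h, stand at a ratio of 0.685.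

The earlier runs and the new flask stem from a simulated flask for an exercise; scatter was added.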